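**Plan**

1. Retrosynthetic cuts: first the interflavan bond C4(upper)–C6(lower) (Friedel–Crafts), then in each flavan unit the aryl ether bond O1–C8a together with C2–C3. Both units lead back to one 2-fluoroaryl ketone and 3,4-bis(benzyloxy)benzaldehyde.
2. Enabling feature: in ring C of both units O1 is bound to a ring A carbon (C8a) that is ortho to the benzylic C4. A temporary C4 carbonyl makes C3–H acidic and C8a–F displaceable, so an aldol addition followed by SNAr closes ring C onto preformed rings A and B.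
3. The two units are heterochiral at C2 (lower 2R, upper 2S). The annulation is therefore run racemic, and each antipode is harvested by a kinetic resolution through transfer hydrogenation: one run stopped early for the reduced antipode, one run taken past half conversion for the unreduced antipode.
4. Forward order: ketone + aldehyde → racemic trans-flavanone (ring C), PMB removal, the two resolutions. The reduced antipode becomes the lower unit (C4 oxygen removed). The unreduced antipode becomes the upper unit (its C4 oxygen inverts C3 through an epoxide, then serves as leaving group). Union and hydrogenolysis follow.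
5. Stereochemistry: C2/C3 trans by thermodynamic control in the key step; absolute configuration from RuCl[(S,S)-TsDPEN](p-cymene); upper C3 by SN2 epoxide closure; upper C4 by attack of the lower unit anti to the 2-aryl and 3-OH groups.

Key step: step 3

Remark: the sense of the kinetic resolution in steps 5 and 7 is assumed from the usual model of transfer hydrogenation with RuCl[(S,S)-TsDPEN](p-cymene); if it proved opposite, RuCl[(R,R)-TsDPEN](p-cymene) would give the same compounds 15 and 17.

**Route**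

Step 1
Reactants: 1 4-methoxybenzyl alcohol; 2 2-chloro-N-methoxy-N-methylacetamide
Product: 4 N-methoxy-2-[(4-methoxybenzyl)oxy]-N-methylacetamide, via sodium alkoxide 3 (not isolated)
Conditions: NaH, THF, 0 °C; then 2, Bu4NI (cat.), 0 °C → rt
Reagents that add atoms: none
Why: Williamson ether synthesis, in which the alkoxide displaces the carbonyl-activated primary chloride by SN2 while the Weinreb amide is inert to alkoxide at this temperature.

Step 2
Reactants: 5 4-(benzyloxy)-1-bromo-2-fluorobenzene; 4 N-methoxy-2-[(4-methoxybenzyl)oxy]-N-methylacetamide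
Product: 8 1-[4-(benzyloxy)-2-fluorophenyl]-2-[(4-methoxybenzyl)oxy]ethan-1-one, via aryl Grignard reagent 6 (not isolated), via magnesium hemiaminal 7 (not isolated)
Conditions: iPrMgCl·LiCl, THF, −15 °C; then 4, −15 → 0 °C; aq. NH4Cl
Reagents that add atoms: none
Why: Bromine–magnesium exchange (accelerated by the ortho fluorine, cold enough to avoid aryne formation) followed by Weinreb ketone synthesis, in which the chelated adduct 7 prevents a second addition.

Step 3
Reactants: 8 1-[4-(benzyloxy)-2-fluorophenyl]-2-[(4-methoxybenzyl)oxy]ethan-1-one; 9 3,4-bis(benzyloxy)benzaldehyde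
Product: 13 rac-(2R,3R)-7-(benzyloxy)-2-[3,4-bis(benzyloxy)phenyl]-3-[(4-methoxybenzyl)oxy]chroman-4-one (2,3-trans), via potassium enolate 10 (not isolated), via potassium aldolate 11 (not isolated), via cis-flavanone 12 (not isolated)
Conditions: KN(SiMe3)2 (1.0 equiv), THF, −78 °C; 9; −78 °C → rt; DBU (cat.), rt; aq. NH4Cl
Reagents that add atoms: none
Why: KN(SiMe3)2 should give the chelated (Z)-enolate 10 (the C4 carbonyl acidifies C3–H), which adds to aldehyde 9 in an aldol addition (C2–C3), after which the aldolate oxygen of 11 attacks C8a, the fluorine-bearing carbon ortho to the same carbonyl, and fluoride leaves from the Meisenheimer adduct (O1–C8a). The closest known reaction types are tandem aldol–SNAr annulations of activated fluoroarenes and the base-mediated cyclisation of β-hydroxy 2-fluoroaryl ketones to chroman-4-ones. Ring C closes in a 6-endo-trig addition–elimination onto the vinylogous acyl fluoride C8a=C4a–C4=O. C2 and C3 are formed without absolute control (the racemate is wanted because both antipodes are used), and their relative configuration is set thermodynamically, since C3 is epimerisable next to the ketone and DBU should convert cis-12 into trans-13 with both substituents equatorial. The step needs six-ring O-arylation to outrun retro-aldol cleavage, dehydration to the chalcone and five-ring closure, which the PMB ether on O3, the single equivalent of base and the fast intramolecular SNAr ortho to the carbonyl should secure.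

Step 4
Reactants: 13 rac-(2R,3R)-7-(benzyloxy)-2-[3,4-bis(benzyloxy)phenyl]-3-[(4-methoxybenzyl)oxy]chroman-4-one
Product: 14 rac-(2R,3R)-7-(benzyloxy)-2-[3,4-bis(benzyloxy)phenyl]-3-hydroxychroman-4-one
Conditions: DDQ, CH2Cl2/pH 7 buffer, 0 °C → rt
Reagents that add atoms: none
Why: Oxidative PMB ether cleavage (hydride abstraction, then hydrolysis of the oxocarbenium ion), which should spare the benzyl aryl ethers and the ketone-deactivated ring A and leave C2 and C3 untouched under neutral conditions.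

Step 5
Reactants: 14 rac-(2R,3R)-7-(benzyloxy)-2-[3,4-bis(benzyloxy)phenyl]-3-hydroxychroman-4-one
Product: 15 (2R,3S,4R)-7-(benzyloxy)-2-[3,4-bis(benzyloxy)phenyl]chromane-3,4-diol
Conditions: RuCl[(S,S)-TsDPEN](p-cymene) (1 mol %), HCO2H/Et3N (5:2), EtOAc, rt, stopped at about 40% conversion; chromatography
Reagents that add atoms: none
Why: Noyori-type asymmetric transfer hydrogenation used as a kinetic resolution, in which the catalyst fixes the face of hydride delivery (new C4 centre, 4R) and only the (2R,3R) enantiomer can accept it by axial attack to the all-equatorial diol, while stopping short of half conversion should keep the slow (2S,3S) ketone out of the diol fraction.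

Step 6
Reactants: 15 (2R,3S,4R)-7-(benzyloxy)-2-[3,4-bis(benzyloxy)phenyl]chromane-3,4-diol
Product: 16 (2R,3S)-7-(benzyloxy)-2-[3,4-bis(benzyloxy)phenyl]chroman-3-ol
Conditions: Et3SiH (excess), TFA, CH2Cl2, 0 °C
Reagents that add atoms: none
Why: Ionic hydrogenation, in which TFA ionises the C4 hydroxyl to a cation stabilised by O1 and the 7-benzyloxy group and excess silane traps it before it can alkylate a second molecule, C2 and C3 not being involved.

Step 7
Reactants: 14 rac-(2R,3R)-7-(benzyloxy)-2-[3,4-bis(benzyloxy)phenyl]-3-hydroxychroman-4-one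
Product: 17 (2S,3S)-7-(benzyloxy)-2-[3,4-bis(benzyloxy)phenyl]-3-hydroxychroman-4-one
Conditions: RuCl[(S,S)-TsDPEN](p-cymene) (1 mol %), HCO2H/Et3N (5:2), EtOAc, rt, run to about 60% conversion; chromatography
Reagents that add atoms: none
Why: The same kinetic resolution by asymmetric transfer hydrogenation, run on a second portion of 14 and driven past half conversion so that the fast (2R,3R) ketone should be consumed entirely as the diol and the slow (2S,3S) ketone, whose C2 and C3 centres come from step 3, should be left in high enantiomeric purity and separated from the far more polar diol.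

Step 8
Reactants: 17 (2S,3S)-7-(benzyloxy)-2-[3,4-bis(benzyloxy)phenyl]-3-hydroxychroman-4-one
Product: 18 (2S,3S)-7-(benzyloxy)-2-[3,4-bis(benzyloxy)phenyl]-4-oxochroman-3-yl methanesulfonate
Conditions: MsCl, Et3N, CH2Cl2, −20 °C
Reagents that add atoms: methanesulfonyl chloride, CS(=O)(=O)Cl
Why: Sulfonylation of the only hydroxyl group, run cold so that the amine does not enolise the ketone or open ring C.

Step 9
Reactants: 18 (2S,3S)-7-(benzyloxy)-2-[3,4-bis(benzyloxy)phenyl]-4-oxochroman-3-yl methanesulfonate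
Product: 21 (2S,3S,4R)-7-(benzyloxy)-2-[3,4-bis(benzyloxy)phenyl]-4-methoxychroman-3-ol, via hydroxy mesylate 19 (not isolated), via epoxide 20 (not isolated)
Conditions: NaBH4, MeOH/THF, −20 °C → rt; then AcOH to pH 5, rt
Reagents that add atoms: methanol, CO
Why: Axial hydride attack should place the C4 oxygen trans to the mesylate, the resulting alkoxide closes the epoxide by intramolecular SN2 (3-exo-tet, as in halohydrin-to-epoxide closure) with inversion at C3, and acid-catalysed methanolysis at the benzylic C4 leaves the oxygen on C3 cis to the 2-aryl group (the C4 epimer of 21 would be equally usable in step 10).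

Step 10
Reactants: 21 (2S,3S,4R)-7-(benzyloxy)-2-[3,4-bis(benzyloxy)phenyl]-4-methoxychroman-3-ol; 16 (2R,3S)-7-(benzyloxy)-2-[3,4-bis(benzyloxy)phenyl]chroman-3-ol
Product: 23 (2S,3S,4S)-7-(benzyloxy)-2-[3,4-bis(benzyloxy)phenyl]-4-{(2R,3S)-7-(benzyloxy)-2-[3,4-bis(benzyloxy)phenyl]-3-hydroxychroman-6-yl}chroman-3-ol, via flavan-4-yl cation 22 (not isolated)
Conditions: TMSOTf (0.2 equiv), 16 (3 equiv), CH2Cl2, −78 → −30 °C; Et3N quench
Reagents that add atoms: none
Why: Lewis acid-promoted Friedel–Crafts alkylation, in which C6 of 16 (para to O1, ortho to the 7-benzyloxy group, less hindered than C8) attacks cation 22 on the face anti to both the 2-aryl and 3-hydroxyl groups, giving the 3,4-trans bond, while excess 16 suppresses self-condensation.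

Step 11
Reactants: 23 (2S,3S,4S)-7-(benzyloxy)-2-[3,4-bis(benzyloxy)phenyl]-4-{(2R,3S)-7-(benzyloxy)-2-[3,4-bis(benzyloxy)phenyl]-3-hydroxychroman-6-yl}chroman-3-ol
Product: 24 (2S,3S,4R)-2-(3,4-dihydroxyphenyl)-4-[(2R,3S)-2-(3,4-dihydroxyphenyl)-3,7-dihydroxychroman-6-yl]chromane-3,7-diol
Conditions: H2 (1 atm), Pd(OH)2/C, THF/MeOH/H2O, rt
Reagents that add atoms: none
Why: Hydrogenolysis of the six benzyl aryl ethers under neutral conditions, which should leave the interflavan bond, the benzylic C2–O bonds and all five stereocentres intact.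

**Compound list**

1 | 4-methoxybenzyl alcohol | COc1ccc(CO)cc1 | starting material
2 | 2-chloro-N-methoxy-N-methylacetamide | ClCC(=O)N(C)OC | starting material
3 | sodium 4-methoxybenzyl oxide | [Na+].[O-]Cc1ccc(OC)cc1 | intermediate
4 | N-methoxy-2-[(4-methoxybenzyl)oxy]-N-methylacetamide | COc1ccc(COCC(=O)N(C)OC)cc1 | intermediate
5 | 4-(benzyloxy)-1-bromo-2-fluorobenzene | Fc1cc(OCc2ccccc2)ccc1Br | starting material
6 | [4-(benzyloxy)-2-fluorophenyl]magnesium chloride | Fc1cc(OCc2ccccc2)ccc1[Mg]Cl | intermediate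
7 | chloromagnesium N,O-hemiaminal from 6 and 4 (racemic at the new carbon) | CON(C)C(O[Mg]Cl)(COCc1ccc(OC)cc1)c1ccc(OCc2ccccc2)cc1F | intermediate
8 | 1-[4-(benzyloxy)-2-fluorophenyl]-2-[(4-methoxybenzyl)oxy]ethan-1-one | COc1ccc(COCC(=O)c2ccc(OCc3ccccc3)cc2F)cc1 | intermediate
9 | 3,4-bis(benzyloxy)benzaldehyde | O=Cc1ccc(OCc2ccccc2)c(OCc2ccccc2)c1 | starting material
10 | potassium (Z)-enolate of 8 | [K+].[O-]/C(=C\OCc1ccc(OC)cc1)c1ccc(OCc2ccccc2)cc1F | intermediate
11 | potassium aldolate from 10 and 9 (syn and anti, racemic; configuration not defined) | [K+].[O-]C(c1ccc(OCc2ccccc2)c(OCc2ccccc2)c1)C(OCc1ccc(OC)cc1)C(=O)c1ccc(OCc2ccccc2)cc1F | intermediate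
12 | rac-(2R,3S)-7-(benzyloxy)-2-[3,4-bis(benzyloxy)phenyl]-3-[(4-methoxybenzyl)oxy]chroman-4-one (2,3-cis; both enantiomers shown) | c1ccccc1COc1ccc2c(c1)O[C@H](c1ccc(OCc3ccccc3)c(OCc3ccccc3)c1)[C@H](OCc1ccc(OC)cc1)C2=O.c1ccccc1COc1ccc2c(c1)O[C@@H](c1ccc(OCc3ccccc3)c(OCc3ccccc3)c1)[C@@H](OCc1ccc(OC)cc1)C2=O | intermediate
13 | rac-(2R,3R)-7-(benzyloxy)-2-[3,4-bis(benzyloxy)phenyl]-3-[(4-methoxybenzyl)oxy]chroman-4-one (2,3-trans; both enantiomers shown) | c1ccccc1COc1ccc2c(c1)O[C@H](c1ccc(OCc3ccccc3)c(OCc3ccccc3)c1)[C@@H](OCc1ccc(OC)cc1)C2=O.c1ccccc1COc1ccc2c(c1)O[C@@H](c1ccc(OCc3ccccc3)c(OCc3ccccc3)c1)[C@H](OCc1ccc(OC)cc1)C2=O | intermediate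
14 | rac-(2R,3R)-7-(benzyloxy)-2-[3,4-bis(benzyloxy)phenyl]-3-hydroxychroman-4-one (2,3-trans; both enantiomers shown) | c1ccccc1COc1ccc2c(c1)O[C@H](c1ccc(OCc3ccccc3)c(OCc3ccccc3)c1)[C@@H](O)C2=O.c1ccccc1COc1ccc2c(c1)O[C@@H](c1ccc(OCc3ccccc3)c(OCc3ccccc3)c1)[C@H](O)C2=O | intermediate
15 | (2R,3S,4R)-7-(benzyloxy)-2-[3,4-bis(benzyloxy)phenyl]chromane-3,4-diol (2,3-trans-3,4-trans) | c1ccccc1COc1ccc2c(c1)O[C@H](c1ccc(OCc3ccccc3)c(OCc3ccccc3)c1)[C@@H](O)[C@@H]2O | intermediate
16 | (2R,3S)-7-(benzyloxy)-2-[3,4-bis(benzyloxy)phenyl]chroman-3-ol (tri-O-benzylfisetinidol) | c1ccccc1COc1ccc2c(c1)O[C@H](c1ccc(OCc3ccccc3)c(OCc3ccccc3)c1)[C@@H](O)C2 | intermediate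
17 | (2S,3S)-7-(benzyloxy)-2-[3,4-bis(benzyloxy)phenyl]-3-hydroxychroman-4-one | c1ccccc1COc1ccc2c(c1)O[C@@H](c1ccc(OCc3ccccc3)c(OCc3ccccc3)c1)[C@H](O)C2=O | intermediate
18 | (2S,3S)-7-(benzyloxy)-2-[3,4-bis(benzyloxy)phenyl]-4-oxochroman-3-yl methanesulfonate | c1ccccc1COc1ccc2c(c1)O[C@@H](c1ccc(OCc3ccccc3)c(OCc3ccccc3)c1)[C@H](OS(C)(=O)=O)C2=O | intermediate
19 | (2S,3R,4S)-7-(benzyloxy)-2-[3,4-bis(benzyloxy)phenyl]-4-hydroxychroman-3-yl methanesulfonate | c1ccccc1COc1ccc2c(c1)O[C@@H](c1ccc(OCc3ccccc3)c(OCc3ccccc3)c1)[C@H](OS(C)(=O)=O)[C@H]2O | intermediate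
20 | (2S,3S,4S)-7-(benzyloxy)-2-[3,4-bis(benzyloxy)phenyl]-3,4-epoxychromane (epoxide oxygen on the face of the 2-aryl group) | c1ccccc1COc1ccc2c(c1)O[C@@H](c1ccc(OCc3ccccc3)c(OCc3ccccc3)c1)[C@H]4O[C@@H]24 | intermediate
21 | (2S,3S,4R)-7-(benzyloxy)-2-[3,4-bis(benzyloxy)phenyl]-4-methoxychroman-3-ol (2,3-cis-3,4-trans) | c1ccccc1COc1ccc2c(c1)O[C@@H](c1ccc(OCc3ccccc3)c(OCc3ccccc3)c1)[C@@H](O)[C@@H]2OC | intermediate
22 | (2S,3S)-7-(benzyloxy)-2-[3,4-bis(benzyloxy)phenyl]-3-hydroxychroman-4-ylium triflate | c1ccccc1COc1ccc2c(c1)O[C@@H](c1ccc(OCc3ccccc3)c(OCc3ccccc3)c1)[C@@H](O)[CH+]2.[O-]S(=O)(=O)C(F)(F)F | intermediate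
23 | (2S,3S,4S)-7-(benzyloxy)-2-[3,4-bis(benzyloxy)phenyl]-4-{(2R,3S)-7-(benzyloxy)-2-[3,4-bis(benzyloxy)phenyl]-3-hydroxychroman-6-yl}chroman-3-ol (the C4 descriptor differs from that of 24 only through the priority change caused by the benzyl groups) | c1ccccc1COc1ccc2c(c1)O[C@@H](c1ccc(OCc3ccccc3)c(OCc3ccccc3)c1)[C@@H](O)[C@@H]2c1cc2c(cc1OCc1ccccc1)O[C@H](c1ccc(OCc3ccccc3)c(OCc3ccccc3)c1)[C@@H](O)C2 | intermediate
24 | (2S,3S,4R)-2-(3,4-dihydroxyphenyl)-4-[(2R,3S)-2-(3,4-dihydroxyphenyl)-3,7-dihydroxychroman-6-yl]chromane-3,7-diol | Oc1ccc2c(c1)O[C@@H](c1ccc(O)c(O)c1)[C@@H](O)[C@@H]2c1cc2c(cc1O)O[C@H](c1ccc(O)c(O)c1)[C@@H](O)C2 | target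

**Summary**

Total step count: 11. Longest linear sequence: 9 steps (steps 1, 2, 3, 4, 7, 8, 9, 10 and 11).

Steps most likely to fail, with fallbacks:

Step 5. The rate difference between the two enantiomers of 14 may be too small, or 14 may racemise by ring opening and re-closure in the buffered medium, so that the diol is not obtained enantiopure; the same weakness would affect step 7. The fallback moves the resolution to an enzymatic acyl transfer and sets out from 14. NaBH4 reduces the racemate to the racemic 2,3-trans-3,4-trans diol F1. A lipase (Burkholderia cepacia lipase, vinyl acetate, t-BuOMe) should then acetylate the benzylic 4-hydroxyl of one enantiomer, taken here by assumption as the (2S,3R,4S) diol, to give the 4-O-acetate F2. The (2R,3S,4R) diol is left untouched, and the route is rejoined there at 15. Methanolysis of F2 (K2CO3, MeOH) gives the (2S,3R,4S) diol F3, and MnO2 oxidises its benzylic alcohol back to the ketone, rejoining the route at 17, so that step 7 is replaced as well.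

Step 9. Hydride attack may give the 3,4-cis alcohol, which cannot close, or aryl migration with ring contraction and solvolysis of the mesylate may compete with epoxide closure. The fallback inverts C3 by oxidation and reduction and sets out from 17. NaBH4 followed by HCl in MeOH in the same flask (through the diol F3) gives the 2,3-trans 4-methyl ether F4, whose C4 epimer would serve equally. Dess–Martin oxidation gives the 4-methoxychroman-3-one F5. LiBH(s-Bu)3 at −78 °C should attack anti to the 2-aryl and 4-methoxy groups and give the 2,3-cis alcohol F6. This is coupled with 16 under the conditions of step 10 through the same cation 22, and the route is rejoined at 23.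

Step 3. Retro-aldol cleavage of 11 and dehydration to the chalcone may outrun ring closure, and any excess base may open ring C of the product. The fallback builds the same racemic dihydroflavonol by the chalcone epoxide route and sets out from 9. Commercial 1-[4-(benzyloxy)-2-hydroxyphenyl]ethan-1-one F7 is protected (MOMCl, i-Pr2NEt) as the MOM ether F8. Claisen–Schmidt condensation with 9 (KOH, EtOH) gives the (E)-chalcone F9. Weitz–Scheffer epoxidation (H2O2, NaOH) gives the racemic trans-epoxide F10. HCl in MeOH/THF removes the MOM group, and the freed phenol opens the epoxide at the benzylic carbon (6-endo, inversion) to the 2,3-trans product, rejoining the route at 14; steps 1, 2 and 4 are then not needed.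

**Further compounds**

F1 | step 5 | rac-(2R,3S,4R)-7-(benzyloxy)-2-[3,4-bis(benzyloxy)phenyl]chromane-3,4-diol (both enantiomers shown) | c1ccccc1COc1ccc2c(c1)O[C@H](c1ccc(OCc3ccccc3)c(OCc3ccccc3)c1)[C@@H](O)[C@@H]2O.c1ccccc1COc1ccc2c(c1)O[C@@H](c1ccc(OCc3ccccc3)c(OCc3ccccc3)c1)[C@H](O)[C@H]2O
F2 | step 5 | (2S,3S,4S)-7-(benzyloxy)-2-[3,4-bis(benzyloxy)phenyl]-3-hydroxychroman-4-yl acetate (4-O-acetate of the enantiomer of 15) | c1ccccc1COc1ccc2c(c1)O[C@@H](c1ccc(OCc3ccccc3)c(OCc3ccccc3)c1)[C@H](O)[C@H]2OC(C)=O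
F3 | step 5 | (2S,3R,4S)-7-(benzyloxy)-2-[3,4-bis(benzyloxy)phenyl]chromane-3,4-diol | c1ccccc1COc1ccc2c(c1)O[C@@H](c1ccc(OCc3ccccc3)c(OCc3ccccc3)c1)[C@H](O)[C@H]2O
F4 | step 9 | (2S,3R,4S)-7-(benzyloxy)-2-[3,4-bis(benzyloxy)phenyl]-4-methoxychroman-3-ol | c1ccccc1COc1ccc2c(c1)O[C@@H](c1ccc(OCc3ccccc3)c(OCc3ccccc3)c1)[C@H](O)[C@H]2OC
F5 | step 9 | (2S,4S)-7-(benzyloxy)-2-[3,4-bis(benzyloxy)phenyl]-4-methoxychroman-3-one | c1ccccc1COc1ccc2c(c1)O[C@@H](c1ccc(OCc3ccccc3)c(OCc3ccccc3)c1)C(=O)[C@H]2OC
F6 | step 9 | (2S,3S,4S)-7-(benzyloxy)-2-[3,4-bis(benzyloxy)phenyl]-4-methoxychroman-3-ol | c1ccccc1COc1ccc2c(c1)O[C@@H](c1ccc(OCc3ccccc3)c(OCc3ccccc3)c1)[C@@H](O)[C@H]2OC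
F7 | step 3 | 1-[4-(benzyloxy)-2-hydroxyphenyl]ethan-1-one | CC(=O)c1ccc(OCc2ccccc2)cc1O
F8 | step 3 | 1-[4-(benzyloxy)-2-(methoxymethoxy)phenyl]ethan-1-one | CC(=O)c1ccc(OCc2ccccc2)cc1OCOC
F9 | step 3 | (E)-1-[4-(benzyloxy)-2-(methoxymethoxy)phenyl]-3-[3,4-bis(benzyloxy)phenyl]prop-2-en-1-one | O=C(/C=C/c1ccc(OCc2ccccc2)c(OCc2ccccc2)c1)c1ccc(OCc2ccccc2)cc1OCOC
F10 | step 3 | rac-trans-{3-[3,4-bis(benzyloxy)phenyl]oxiran-2-yl}[4-(benzyloxy)-2-(methoxymethoxy)phenyl]methanone (both enantiomers shown) | O=C([C@H]1O[C@@H]1c1ccc(OCc2ccccc2)c(OCc2ccccc2)c1)c1ccc(OCc2ccccc2)cc1OCOC.O=C([C@@H]1O[C@H]1c1ccc(OCc2ccccc2)c(OCc2ccccc2)c1)c1ccc(OCc2ccccc2)cc1OCOC
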